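## Retrosynthetic overview

- Numbering: C1 (carboxyl) to C24 (vinyl terminus); ring A = oxolane (O, C7–C10), ring B = 1,2-dioxane (O–O, C3–C6). The acid comes from its methyl ester, and ring B is closed last at O–C3 by reversible addition of a C6 hydroperoxide to a C2=C3 enoate (trans, diequatorial).
- The O–O unit is put on C6 with inversion through a temporary cyclic peroxy acetal: a C3 hydroperoxy acetal displaces a C6 mesylate, and the ring is then opened again at C3 for olefination.
- Ring A is closed first, at the O–C7 bond, by a heptavalent-rhenium syn-oxidative cyclisation: the O=Re–O unit of the C10 perrhenate adds (3+2) across an (E)-C6=C7 alkene of an acyclic alkenol. C10 alone then sets C7 (2,5-trans) and C6 (threo).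
- Enabling feature: the ring A oxygen on C10 lies four carbons from C7, and the vicinal C7–O (ether) and C6–O (peroxide) bonds map onto the two ends of an (E)-C6=C7 double bond of a 5-hydroxyalkene.
- The alkenol comes from a Julia–Kocienski union of a glutamate-derived lactol (carrying the triene chain, attached by Grignard opening of an epoxy ester) with an acetal sulfone. Ring order: ring A, temporary peroxy-acetal ring, ring B.

Key step: step 11

Remark: the peroxy-acetal carbon C3 is carried as an epimer mixture until it becomes sp2 before the final closure, and the lactol is used as an anomer mixture; all starting materials are taken as commercial.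

## Route

Step 1
Reactants: 1 hex-5-en-1-yne
Product: 2 1-bromohex-5-en-1-yne
Conditions: NBS, AgNO3 (cat.), acetone, rt
Reagents that add atoms: N-bromosuccinimide, O=C1CCC(=O)N1Br
Why: Silver-catalysed electrophilic bromination of the terminal alkyne C–H should give the 1-bromoalkyne without touching the alkene.

Step 2
Reactants: 2 1-bromohex-5-en-1-yne; 3 hept-6-yn-1-ol
Product: 4 tridec-12-ene-6,8-diyn-1-ol
Conditions: CuCl (cat.), NH2OH·HCl, 30% aq. n-BuNH2, Et2O, 0 °C
Reagents that add atoms: none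
Why: Cadiot–Chodkiewicz coupling of the copper acetylide of 3 with bromoalkyne 2 should give the unsymmetrical 1,3-diyne, with the free hydroxyl and the alkene tolerated.

Step 3
Reactants: 4 tridec-12-ene-6,8-diyn-1-ol
Product: 5 (6Z,8Z)-trideca-6,8,12-trien-1-ol
Conditions: Zn dust activated with Cu(OAc)2 and AgNO3, MeOH/H2O, 45 °C
Reagents that add atoms: none
Why: Activated-zinc semi-reduction of conjugated triple bonds in protic medium delivers hydrogen cis to each alkyne and should give the (Z,Z)-diene, while the isolated terminal alkene is not reduced.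

Step 4
Reactants: 5 (6Z,8Z)-trideca-6,8,12-trien-1-ol
Product: 6 (5Z,7Z)-13-bromotrideca-1,5,7-triene
Conditions: CBr4, PPh3, CH2Cl2, 0 °C
Reagents that add atoms: tetrabromomethane, BrC(Br)(Br)Br
Why: Appel bromination converts the primary alcohol into the bromide under neutral conditions that should leave the (Z,Z)-diene unchanged.

Step 5
Reactants: 7 [(2S)-5-oxooxolan-2-yl]methyl 4-methylbenzenesulfonate
Product: 8 methyl 3-[(2S)-oxiran-2-yl]propanoate
Conditions: NaOMe, MeOH, 0 °C to rt
Reagents that add atoms: sodium methoxide, [Na+].[O-]C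
Why: Methanolysis of the lactone frees the secondary alkoxide, which displaces the neighbouring primary tosylate (intramolecular Williamson etherification); the C–O bond at the stereocentre is not broken, so the configuration is retained.

Step 6
Reactants: 6 (5Z,7Z)-13-bromotrideca-1,5,7-triene; 8 methyl 3-[(2S)-oxiran-2-yl]propanoate
Product: 11 (5R)-5-[(7Z,9Z)-tetradeca-7,9,13-trien-1-yl]oxolan-2-one, via trienylmagnesium bromide 9 (not isolated), via hydroxy ester 10 (not isolated)
Conditions: Mg, THF; then 8, CuI (cat.), THF, −40 °C; aq. HCl; then TsOH·H2O (cat.), CH2Cl2, rt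
Reagents that add atoms: none
Why: Copper-catalysed Grignard opening of the terminal epoxide at its CH2 carbon (methyl ester tolerated at low temperature) followed by acid-catalysed lactonisation should give the lactone, the stereocentre being carried over from 8 untouched.

Step 7
Reactants: 11 (5R)-5-[(7Z,9Z)-tetradeca-7,9,13-trien-1-yl]oxolan-2-one
Product: 12 (5R)-5-[(7Z,9Z)-tetradeca-7,9,13-trien-1-yl]oxolan-2-ol (anomer mixture)
Conditions: iBu2AlH, CH2Cl2, −78 °C; then H2O
Reagents that add atoms: none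
Why: Partial reduction of a lactone with iBu2AlH at −78 °C stops at the lactol because the tetrahedral aluminium acetal is stable until work-up.

Step 8
Reactants: 13 4-chloro-1,1-dimethoxybutane; 14 1-phenyl-1H-tetrazole-5-thiol
Product: 15 5-[(4,4-dimethoxybutyl)sulfanyl]-1-phenyl-1H-tetrazole
Conditions: K2CO3, NaI (cat.), DMF, 60 °C
Reagents that add atoms: none
Why: SN2 alkylation of the thiolate by the primary chloride (iodide catalysis) should give the sulfide, the acetal being stable to base.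

Step 9
Reactants: 15 5-[(4,4-dimethoxybutyl)sulfanyl]-1-phenyl-1H-tetrazole
Product: 16 5-[(4,4-dimethoxybutyl)sulfonyl]-1-phenyl-1H-tetrazole
Conditions: mCPBA, NaHCO3, CH2Cl2, 0 °C to rt
Reagents that add atoms: 3-chloroperoxybenzoic acid, OOC(=O)c1cccc(Cl)c1
Why: Buffered peracid oxidation takes the sulfide to the sulfone while the hydrogencarbonate protects the dimethyl acetal.

Step 10
Reactants: 12 (5R)-5-[(7Z,9Z)-tetradeca-7,9,13-trien-1-yl]oxolan-2-ol; 16 5-[(4,4-dimethoxybutyl)sulfonyl]-1-phenyl-1H-tetrazole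
Product: 17 (4E,8R,15Z,17Z)-1,1-dimethoxydocosa-4,15,17,21-tetraen-8-ol
Conditions: KN(SiMe3)2 (excess), DME, −60 °C to rt
Reagents that add atoms: none
Why: Julia–Kocienski olefination on the open hydroxy-aldehyde form of the lactol (one extra equivalent of base for the hydroxyl) should give the (E)-C6=C7 alkene, as expected for a phenyltetrazolyl sulfone with a potassium counter-ion in DME.

Step 11
Reactants: 17 (4E,8R,15Z,17Z)-1,1-dimethoxydocosa-4,15,17,21-tetraen-8-ol
Product: 20 (1S)-4,4-dimethoxy-1-[(2S,5R)-5-[(7Z,9Z)-tetradeca-7,9,13-trien-1-yl]oxolan-2-yl]butan-1-ol, via alkyl perrhenate 18 (not isolated), via pentavalent rhenium alkoxide 19 (not isolated)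
Conditions: Re2O7, 2,6-lutidine, CH2Cl2, rt; then aq. NaHCO3
Reagents that add atoms: dirhenium heptoxide, O=[Re](=O)(=O)O[Re](=O)(=O)=O
Why: Alcohol 17 condenses with Re2O7 to alkyl perrhenate 18, whose O=Re–O unit adds suprafacially across the tethered C6=C7 double bond in an intramolecular (3+2) cycloaddition to give pentavalent rhenium alkoxide 19, which is hydrolysed on work-up. The closest known reaction type is the heptavalent-rhenium syn-oxidative cyclisation of 5-hydroxyalkenes to trans-2,5-disubstituted 2-(hydroxyalkyl)oxolanes. Ring A closes in a 5-exo-trig sense by attack of the C10 oxygen on C7 while an oxo oxygen is delivered to C6, so the O–Re–O bridge acts as a temporary tether that is cleaved afterwards. C7 should be set 2,5-trans to C10 because the C10 side chain sits pseudo-equatorial in the compact perrhenate transition state, and C6 is set by the stereospecific syn addition to the (E)-alkene, which gives the threo (6S,7S) relationship. The step needs chemoselectivity for one of four double bonds, secured by the tether (only C6=C7 can reach the Re=O group bound at C10), and 2,6-lutidine buffers the perrhenic acid so that the dimethyl acetal and the (Z,Z)-diene should survive.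

Step 12
Reactants: 20 (1S)-4,4-dimethoxy-1-[(2S,5R)-5-[(7Z,9Z)-tetradeca-7,9,13-trien-1-yl]oxolan-2-yl]butan-1-ol
Product: 21 (1S)-4,4-dimethoxy-1-[(2S,5R)-5-[(7Z,9Z)-tetradeca-7,9,13-trien-1-yl]oxolan-2-yl]butyl methanesulfonate
Conditions: MsCl, Et3N, CH2Cl2, 0 °C
Reagents that add atoms: methanesulfonyl chloride, CS(=O)(=O)Cl
Why: O-sulfonylation of the secondary alcohol proceeds with retention at C6 and installs the leaving group for the later inversion.

Step 13
Reactants: 21 (1S)-4,4-dimethoxy-1-[(2S,5R)-5-[(7Z,9Z)-tetradeca-7,9,13-trien-1-yl]oxolan-2-yl]butyl methanesulfonate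
Product: 22 (1S)-4-hydroperoxy-4-methoxy-1-[(2S,5R)-5-[(7Z,9Z)-tetradeca-7,9,13-trien-1-yl]oxolan-2-yl]butyl methanesulfonate (C4 epimers)
Conditions: H2O2·urea, Sc(OTf)3 (cat.), MeOH, rt
Reagents that add atoms: hydrogen peroxide (as its urea adduct), OO
Why: Lewis-acid-catalysed acetal exchange should trap the oxocarbenium ion of the dimethyl acetal with H2O2 to give the α-methoxy hydroperoxide, methanol as solvent suppressing the bis-hydroperoxide.

Step 14
Reactants: 22 (1S)-4-hydroperoxy-4-methoxy-1-[(2S,5R)-5-[(7Z,9Z)-tetradeca-7,9,13-trien-1-yl]oxolan-2-yl]butyl methanesulfonate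
Product: 23 (6R)-3-methoxy-6-[(2S,5R)-5-[(7Z,9Z)-tetradeca-7,9,13-trien-1-yl]oxolan-2-yl]-1,2-dioxane (C3 epimers)
Conditions: KOtBu (1 equiv), 18-crown-6, THF, 0 °C
Reagents that add atoms: none
Why: Intramolecular alkylation of the hydroperoxy acetal (6-exo-tet SN2 by the peroxy anion) should displace the mesylate with inversion and so set (6R), one equivalent of base being used to avoid Kornblum–DeLaMare cleavage of the product.

Step 15
Reactants: 23 (6R)-3-methoxy-6-[(2S,5R)-5-[(7Z,9Z)-tetradeca-7,9,13-trien-1-yl]oxolan-2-yl]-1,2-dioxane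
Product: 24 (6R)-6-[(2S,5R)-5-[(7Z,9Z)-tetradeca-7,9,13-trien-1-yl]oxolan-2-yl]-1,2-dioxan-3-ol (C3 epimers)
Conditions: aq. HCl (0.5 M), THF, rt
Reagents that add atoms: water, O
Why: Acid hydrolysis of the cyclic peroxy acetal through its peroxycarbenium ion should give the peroxy-hemiacetal without touching the O–O bond or the stereocentres.

Step 16
Reactants: 24 (6R)-6-[(2S,5R)-5-[(7Z,9Z)-tetradeca-7,9,13-trien-1-yl]oxolan-2-yl]-1,2-dioxan-3-ol; 25 methyl 2-(triphenylphosphoranylidene)acetate
Product: 27 methyl 2-[(3R,6R)-6-[(2S,5R)-5-[(7Z,9Z)-tetradeca-7,9,13-trien-1-yl]oxolan-2-yl]-1,2-dioxan-3-yl]acetate, via hydroperoxy enoate 26 (not isolated)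
Conditions: 25, CH2Cl2, rt; then Et2NH, CF3CH2OH, rt
Reagents that add atoms: none
Why: Proposed new method: ring-chain tautomerism of peroxy-hemiacetal 24 exposes the 4-hydroperoxy aldehyde, which the stabilised ylide should olefinate (E) faster than it attacks the poorly electrophilic O–O bond of an alkyl hydroperoxide, and the amine then triggers 6-exo-trig conjugate addition of the hydroperoxide to the enoate; the closest known reaction types are the Wittig/oxa-Michael conversion of lactols into C-glycosides and the amine-promoted cyclisation of hydroperoxy enoates to 1,2-dioxane-3-acetates; C3 should be set trans to C6 (both substituents equatorial on the chair) because the addition is reversible under the basic conditions.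

Step 17
Reactants: 27 methyl 2-[(3R,6R)-6-[(2S,5R)-5-[(7Z,9Z)-tetradeca-7,9,13-trien-1-yl]oxolan-2-yl]-1,2-dioxan-3-yl]acetate
Product: 28 2-[(3R,6R)-6-[(2S,5R)-5-[(7Z,9Z)-tetradeca-7,9,13-trien-1-yl]oxolan-2-yl]-1,2-dioxan-3-yl]acetic acid (target)
Conditions: LiOH, THF/H2O, 0 °C; then aq. HCl to pH 4
Reagents that add atoms: lithium hydroxide, [Li+].[OH-]
Why: Saponification of the methyl ester with LiOH at 0 °C is the standard release of 1,2-dioxane-3-acetic acids and should leave the dialkyl peroxide, the oxolane and the triene intact.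

## Compound list

1 | hex-5-en-1-yne | C#CCCC=C | starting material
2 | 1-bromohex-5-en-1-yne | BrC#CCCC=C | intermediate
3 | hept-6-yn-1-ol | OCCCCCC#C | starting material
4 | tridec-12-ene-6,8-diyn-1-ol | OCCCCCC#CC#CCCC=C | intermediate
5 | (6Z,8Z)-trideca-6,8,12-trien-1-ol | OCCCCC/C=C\C=C/CCC=C | intermediate
6 | (5Z,7Z)-13-bromotrideca-1,5,7-triene | BrCCCCC/C=C\C=C/CCC=C | intermediate
7 | [(2S)-5-oxooxolan-2-yl]methyl 4-methylbenzenesulfonate | O=C1CC[C@@H](COS(=O)(=O)c2ccc(C)cc2)O1 | starting material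
8 | methyl 3-[(2S)-oxiran-2-yl]propanoate | COC(=O)CC[C@H]1CO1 | intermediate
9 | [(6Z,8Z)-trideca-6,8,12-trien-1-yl]magnesium bromide | Br[Mg]CCCCC/C=C\C=C/CCC=C | intermediate
10 | methyl (4R,11Z,13Z)-4-hydroxyoctadeca-11,13,17-trienoate | COC(=O)CC[C@H](O)CCCCCC/C=C\C=C/CCC=C | intermediate
11 | (5R)-5-[(7Z,9Z)-tetradeca-7,9,13-trien-1-yl]oxolan-2-one | O=C1CC[C@@H](CCCCCC/C=C\C=C/CCC=C)O1 | intermediate
12 | (5R)-5-[(7Z,9Z)-tetradeca-7,9,13-trien-1-yl]oxolan-2-ol (anomer mixture) | OC1CC[C@@H](CCCCCC/C=C\C=C/CCC=C)O1 | intermediate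
13 | 4-chloro-1,1-dimethoxybutane | COC(OC)CCCCl | starting material
14 | 1-phenyl-1H-tetrazole-5-thiol | SC1=NN=NN1c1ccccc1 | starting material
15 | 5-[(4,4-dimethoxybutyl)sulfanyl]-1-phenyl-1H-tetrazole | COC(OC)CCCSC1=NN=NN1c1ccccc1 | intermediate
16 | 5-[(4,4-dimethoxybutyl)sulfonyl]-1-phenyl-1H-tetrazole | COC(OC)CCCS(=O)(=O)C1=NN=NN1c1ccccc1 | intermediate
17 | (4E,8R,15Z,17Z)-1,1-dimethoxydocosa-4,15,17,21-tetraen-8-ol | COC(OC)CC/C=C/CC[C@H](O)CCCCCC/C=C\C=C/CCC=C | intermediate
18 | (4E,8R,15Z,17Z)-1,1-dimethoxydocosa-4,15,17,21-tetraen-8-yl perrhenate | COC(OC)CC/C=C/CC[C@H](O[Re](=O)(=O)=O)CCCCCC/C=C\C=C/CCC=C | intermediate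
19 | pentavalent rhenium (dioxo) alkoxide of alcohol 20, bound through the carbinol oxygen | C=CCC/C=C\C=C/CCCCCC[C@@H]1CC[C@@H]([C@@H](O[Re](=O)=O)CCC(OC)OC)O1 | intermediate
20 | (1S)-4,4-dimethoxy-1-[(2S,5R)-5-[(7Z,9Z)-tetradeca-7,9,13-trien-1-yl]oxolan-2-yl]butan-1-ol | C=CCC/C=C\C=C/CCCCCC[C@@H]1CC[C@@H]([C@@H](O)CCC(OC)OC)O1 | intermediate
21 | (1S)-4,4-dimethoxy-1-[(2S,5R)-5-[(7Z,9Z)-tetradeca-7,9,13-trien-1-yl]oxolan-2-yl]butyl methanesulfonate | C=CCC/C=C\C=C/CCCCCC[C@@H]1CC[C@@H]([C@@H](OS(C)(=O)=O)CCC(OC)OC)O1 | intermediate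
22 | (1S)-4-hydroperoxy-4-methoxy-1-[(2S,5R)-5-[(7Z,9Z)-tetradeca-7,9,13-trien-1-yl]oxolan-2-yl]butyl methanesulfonate (C4 epimers) | C=CCC/C=C\C=C/CCCCCC[C@@H]1CC[C@@H]([C@@H](OS(C)(=O)=O)CCC(OC)OO)O1 | intermediate
23 | (6R)-3-methoxy-6-[(2S,5R)-5-[(7Z,9Z)-tetradeca-7,9,13-trien-1-yl]oxolan-2-yl]-1,2-dioxane (C3 epimers) | C=CCC/C=C\C=C/CCCCCC[C@@H]1CC[C@@H]([C@H]2CCC(OC)OO2)O1 | intermediate
24 | (6R)-6-[(2S,5R)-5-[(7Z,9Z)-tetradeca-7,9,13-trien-1-yl]oxolan-2-yl]-1,2-dioxan-3-ol (C3 epimers) | C=CCC/C=C\C=C/CCCCCC[C@@H]1CC[C@@H]([C@H]2CCC(O)OO2)O1 | intermediate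
25 | methyl 2-(triphenylphosphoranylidene)acetate | COC(=O)C=P(c1ccccc1)(c1ccccc1)c1ccccc1 | starting material
26 | methyl (2E,6R)-6-hydroperoxy-6-[(2S,5R)-5-[(7Z,9Z)-tetradeca-7,9,13-trien-1-yl]oxolan-2-yl]hex-2-enoate | C=CCC/C=C\C=C/CCCCCC[C@@H]1CC[C@@H]([C@H](OO)CC/C=C/C(=O)OC)O1 | intermediate
27 | methyl 2-[(3R,6R)-6-[(2S,5R)-5-[(7Z,9Z)-tetradeca-7,9,13-trien-1-yl]oxolan-2-yl]-1,2-dioxan-3-yl]acetate | C=CCC/C=C\C=C/CCCCCC[C@@H]1CC[C@@H]([C@H]2CC[C@H](CC(=O)OC)OO2)O1 | intermediate
28 | 2-[(3R,6R)-6-[(2S,5R)-5-[(7Z,9Z)-tetradeca-7,9,13-trien-1-yl]oxolan-2-yl]-1,2-dioxan-3-yl]acetic acid | C=CCC/C=C\C=C/CCCCCC[C@@H]1CC[C@@H]([C@H]2CC[C@H](CC(=O)O)OO2)O1 | target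

## Step count and risks

Total step count: 17. Longest linear sequence: 14 steps (steps 1–4, 6, 7, 10–17).

Steps most likely to fail:

1. Step 16 (proposed new method). The ylide may reduce the hydroperoxide of the open tautomer before olefination, or the conjugate addition may stop at a kinetic cis/trans mixture instead of equilibrating to trans. The fallback uses known reaction types and sets out from mesylate 21. Acetal hydrolysis (PPTS, acetone/H2O) would give the mesyloxy aldehyde F1, and Wittig olefination with 25 the enoate mesylate F2. Intermolecular SN2 displacement with 2-methoxyprop-2-yl hydroperoxide and CsOH·H2O in DMF (inversion at C6) would give the peroxy ketal F3. Cleavage of the ketal with AcOH/H2O/THF would release hydroperoxy enoate 26, which is cyclised with Et2NH in CF3CH2OH, and the route is rejoined at ester 27.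

2. Step 11 (key step). Perrhenic acid may cleave the dimethyl acetal or isomerise the (Z,Z)-diene, the (3+2) addition may be sluggish for the 1,2-disubstituted alkene, or the 2,5-trans preference may be incomplete. The fallback sets out from alkenol 17. A Mukaiyama-type aerobic oxidative cyclisation with Co(modp)2 (bis[1-(morpholine-4-carbonyl)-4,4-dimethylpentane-1,3-dionato]cobalt, divalent cobalt), O2 and tBuOOH in iPrOH should close the 2,5-trans oxolane but leave C6 uncontrolled, giving the carbinol epimer mixture F4. Dess–Martin oxidation would converge this on the ketone F5, and Felkin–Anh reduction with LiBH(sBu)3 at −78 °C should give the threo alcohol, rejoining the route at 20.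

3. Step 14. Substitution at the hindered C6, flanked by the ring A oxygen, may be slow, and elimination or base-induced O–O cleavage may compete. The fallback sets out from alcohol 20. Triflation (Tf2O, 2,6-lutidine, CH2Cl2, −78 °C) would give the triflate F6. Intermolecular displacement with 2-methoxyprop-2-yl hydroperoxide and KOtBu in THF (SN2 of an oxygen-flanked secondary triflate, as in carbohydrate chemistry, with inversion) would give the peroxy ketal F7. Aqueous acid (AcOH/H2O, then dilute HCl) would remove the peroxy ketal and the dimethyl acetal together, and the freed hydroperoxy aldehyde closes to the peroxy-hemiacetal, rejoining the route at 24.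

Further compounds
F1 | step 16 | (4S)-4-(methanesulfonyloxy)-4-[(2S,5R)-5-[(7Z,9Z)-tetradeca-7,9,13-trien-1-yl]oxolan-2-yl]butanal | C=CCC/C=C\C=C/CCCCCC[C@@H]1CC[C@@H]([C@@H](OS(C)(=O)=O)CCC=O)O1
F2 | step 16 | methyl (2E,6S)-6-(methanesulfonyloxy)-6-[(2S,5R)-5-[(7Z,9Z)-tetradeca-7,9,13-trien-1-yl]oxolan-2-yl]hex-2-enoate | C=CCC/C=C\C=C/CCCCCC[C@@H]1CC[C@@H]([C@@H](OS(C)(=O)=O)CC/C=C/C(=O)OC)O1
F3 | step 16 | methyl (2E,6R)-6-[(2-methoxypropan-2-yl)peroxy]-6-[(2S,5R)-5-[(7Z,9Z)-tetradeca-7,9,13-trien-1-yl]oxolan-2-yl]hex-2-enoate | C=CCC/C=C\C=C/CCCCCC[C@@H]1CC[C@@H]([C@H](OOC(C)(C)OC)CC/C=C/C(=O)OC)O1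
F4 | step 11 | 4,4-dimethoxy-1-[(2S,5R)-5-[(7Z,9Z)-tetradeca-7,9,13-trien-1-yl]oxolan-2-yl]butan-1-ol (C1 epimers) | C=CCC/C=C\C=C/CCCCCC[C@@H]1CC[C@@H](C(O)CCC(OC)OC)O1
F5 | step 11 | 4,4-dimethoxy-1-[(2S,5R)-5-[(7Z,9Z)-tetradeca-7,9,13-trien-1-yl]oxolan-2-yl]butan-1-one | C=CCC/C=C\C=C/CCCCCC[C@@H]1CC[C@@H](C(=O)CCC(OC)OC)O1
F6 | step 14 | (1S)-4,4-dimethoxy-1-[(2S,5R)-5-[(7Z,9Z)-tetradeca-7,9,13-trien-1-yl]oxolan-2-yl]butyl trifluoromethanesulfonate | C=CCC/C=C\C=C/CCCCCC[C@@H]1CC[C@@H]([C@@H](OS(=O)(=O)C(F)(F)F)CCC(OC)OC)O1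
F7 | step 14 | (2S,5R)-2-[(1R)-4,4-dimethoxy-1-[(2-methoxypropan-2-yl)peroxy]butyl]-5-[(7Z,9Z)-tetradeca-7,9,13-trien-1-yl]oxolane | C=CCC/C=C\C=C/CCCCCC[C@@H]1CC[C@@H]([C@H](OOC(C)(C)OC)CCC(OC)OC)O1
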